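**Remark on the chemistry (assumption):** 4-fluoro-2,6-dimethoxybenzaldehyde (16), 4-hydroxy-2,6-dimethoxybenzaldehyde (6) and syringaldehyde (10) are taken as catalogue building blocks. The target is achiral, so no stereocentre has to be set.

## Retrosynthetic overview

1. Target 26 comes from the pentaphenol 25 by cleavage of thirteen methyl ethers.
2. The feature used (rings A–G in SMILES order; C1 = ring carbon bonded to the ether oxygen on the ring-A side): the C4–OH of rings B, C, E, F and G. Each lies between oxygenated C3 and C5 and para to the C1 ether carbon; in B and F it is also ortho to the C5 ether carbon. Each is written as C4–CHO, so 25 comes from pentaaldehyde 23 by a fivefold Dakin oxidation.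
3. In 23 the formyl groups activate fluoride displacement for five ethers (A–O–B, B–O–C, D–O–E, E–O–F, F–O–G). The sixth ether, ring C C6–O–C1 ring D, is meta to the ring C formyl group and is made by copper coupling.
4. Assembly order: A→B→C by SNAr on 2,4,6-trifluorobenzaldehyde, ring D by Ullmann coupling, ring E by SNAr, Br→OH on ring E, then F and G by SNAr. No ring is formed; all seven benzene rings are bought.

Key step: step 16

## Route

Step 1
Reactants: 1 2,4,6-trimethoxybenzaldehyde
Product: 3 2,4,6-trimethoxyphenol, via 2,4,6-trimethoxyphenyl formate 2 (not isolated)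
Conditions: mCPBA (1.2 equiv), CH2Cl2, 0 °C → rt; Me2S; then K2CO3 (cat.), MeOH, rt, Ar
Reagents that add atoms: mCPBA, OOC(=O)c1cccc(Cl)c1
Why: Dakin-type Baeyer–Villiger oxidation, in which the electron-rich 2,4,6-trimethoxyphenyl group migrates in the Criegee adduct in preference to hydride and the formate is removed by methanolysis.

Step 2
Reactants: 3 2,4,6-trimethoxyphenol; 4 2,4,6-trifluorobenzaldehyde
Product: 5 2,6-difluoro-4-(2,4,6-trimethoxyphenoxy)benzaldehyde
Conditions: K2CO3, DMF, 0 °C → rt, Ar; 4 in slight excess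
Reagents that add atoms: none
Why: SNAr (addition–elimination) at C4 of 4, since the fluoride para to the formyl group is the most electrophilic and least shielded site for a bulky 2,6-disubstituted phenoxide in a dipolar aprotic solvent.

Step 3
Reactants: 6 4-hydroxy-2,6-dimethoxybenzaldehyde
Product: 7 4-hydroxy-3-iodo-2,6-dimethoxybenzaldehyde
Conditions: NIS (1.0 equiv), TsOH (cat.), MeCN, 0 °C → rt
Reagents that add atoms: N-iodosuccinimide, O=C1CCC(=O)N1I
Why: Electrophilic aromatic iodination at C3 (equivalent to C5), the only free positions, ortho to the hydroxyl and meta to the formyl group; one equivalent should stop at the mono-iodide.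

Step 4
Reactants: 5 2,6-difluoro-4-(2,4,6-trimethoxyphenoxy)benzaldehyde; 7 4-hydroxy-3-iodo-2,6-dimethoxybenzaldehyde
Product: 8 2-fluoro-6-(4-formyl-2-iodo-3,5-dimethoxyphenoxy)-4-(2,4,6-trimethoxyphenoxy)benzaldehyde
Conditions: K2CO3, DMF, 70 °C; 7 (1.0 equiv)
Reagents that add atoms: none
Why: SNAr of one of the two equivalent ortho-fluorides of 5 by the weakly nucleophilic phenoxide of 7; the first aryloxy group deactivates the ring, so mono-substitution is expected, and the aryl iodide is inert without a metal.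

Step 5
Reactants: 8 fluoro iodo trimer A–B–C
Product: 9 2-(4-formyl-2-iodo-3,5-dimethoxyphenoxy)-6-methoxy-4-(2,4,6-trimethoxyphenoxy)benzaldehyde
Conditions: NaOMe (1.1 equiv), THF/MeOH, 0 °C → rt
Reagents that add atoms: sodium methoxide, C[O-].[Na+]
Why: SNAr of the last ortho-fluoride by methoxide; by the element effect fluoride is displaced far faster than the aryloxy groups on the other formyl-activated carbons, so the diaryl ethers should stay intact.

Step 6
Reactants: 10 syringaldehyde (4-hydroxy-3,5-dimethoxybenzaldehyde)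
Product: 11 4-(benzyloxy)-3,5-dimethoxybenzaldehyde
Conditions: BnBr, K2CO3, DMF, 50 °C
Reagents that add atoms: benzyl bromide, BrCc1ccccc1
Why: Williamson ether synthesis on the acidic, para-formyl phenol, which masks the hindered oxygen of the future ring D.

Step 7
Reactants: 11 4-(benzyloxy)-3,5-dimethoxybenzaldehyde
Product: 13 4-(benzyloxy)-3,5-dimethoxyphenol, via 4-(benzyloxy)-3,5-dimethoxyphenyl formate 12 (not isolated)
Conditions: mCPBA (1.3 equiv), CH2Cl2, rt; Me2S; then K2CO3 (cat.), MeOH, rt
Reagents that add atoms: mCPBA, OOC(=O)c1cccc(Cl)c1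
Why: Dakin-type Baeyer–Villiger oxidation in which the para-alkoxy aryl group migrates; it turns the formyl carbon into the unhindered ring D hydroxyl and leaves the benzyl ether untouched.

Step 8
Reactants: 9 iodo trimer A–B–C; 13 4-(benzyloxy)-3,5-dimethoxyphenol
Product: 14 benzyl-protected tetramer A–B–C–D (9 with iodine replaced by a 4-(benzyloxy)-3,5-dimethoxyphenoxy group)
Conditions: CuI (20 mol %), picolinic acid (40 mol %), K3PO4, 13 (2 equiv), DMSO, 90 °C, degassed
Reagents that add atoms: none
Why: Ullmann-type copper-catalysed diaryl ether synthesis with a ligand system developed for hindered partners; it pairs the aryl iodide with an unhindered, electron-rich phenol in excess, tolerates aldehydes, and at 90 °C should not exchange the formyl-activated aryloxy groups.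

Step 9
Reactants: 14 benzyl-protected tetramer A–B–C–D
Product: 15 tetramer phenol A–B–C–D (ring D = 4-hydroxy-3,5-dimethoxyphenoxy)
Conditions: H2 (1 atm), 10% Pd/C, EtOAc, rt; stopped after one equivalent of H2
Reagents that add atoms: none
Why: Palladium-catalysed hydrogenolysis of the benzyl ether, which should be much faster than reduction of the hindered, electron-rich 2,6-dioxygenated benzaldehydes under these conditions.

Step 10
Reactants: 16 4-fluoro-2,6-dimethoxybenzaldehyde
Product: 17 3-bromo-4-fluoro-2,6-dimethoxybenzaldehyde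
Conditions: NBS (1.05 equiv), MeCN, rt
Reagents that add atoms: N-bromosuccinimide, O=C1CCC(=O)N1Br
Why: Electrophilic aromatic bromination at C3 (equivalent to C5), the only free positions, ortho and para to the methoxy groups and meta to the formyl group.

Step 11
Reactants: 15 tetramer phenol A–B–C–D; 17 3-bromo-4-fluoro-2,6-dimethoxybenzaldehyde
Product: 18 pentamer bromide A–B–C–D–E (15 O-arylated on the ring D hydroxyl by a 2-bromo-4-formyl-3,5-dimethoxyphenyl group)
Conditions: Cs2CO3, DMSO, 90 °C; 17 (1.5 equiv)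
Reagents that add atoms: none
Why: SNAr of the fluoride, para to the formyl group and activated by the ortho bromine, by the hindered but electron-rich 2,6-dimethoxyphenoxide; the bromide, meta to the formyl group, is not displaced.

Step 12
Reactants: 18 pentamer bromide A–B–C–D–E
Product: 20 pentamer phenol A–B–C–D–E (18 with Br replaced by OH), via pentamer pinacol boronate 19 (not isolated)
Conditions: B2pin2, XPhos Pd G2 (5 mol %), KOAc, dioxane, 95 °C; then NaBO3·4H2O, THF/H2O, rt
Reagents that add atoms: bis(pinacolato)diboron, CC1(C)OB(OC1(C)C)B1OC(C)(C)C(C)(C)O1 (boron of 19); sodium perborate, [Na+].[O-]B1OO1 (oxygen of 20)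
Why: Miyaura borylation with a bulky biaryl phosphine suited to di-ortho-substituted aryl bromides, then oxidation of the C–B bond by perborate, to which alkoxybenzaldehydes without a free ortho or para hydroxyl should be inert at room temperature.

Step 13
Reactants: 20 pentamer phenol A–B–C–D–E; 4 2,4,6-trifluorobenzaldehyde
Product: 21 hexamer difluoride A–F (20 O-arylated on the ring E hydroxyl by a 3,5-difluoro-4-formylphenyl group)
Conditions: K2CO3, DMF, 0 °C → rt; 4 (1.5 equiv)
Reagents that add atoms: none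
Why: SNAr at the para fluoride of 4, as in step 2; the hindered phenoxide of 20 favours the unshielded C4 even more strongly.

Step 14
Reactants: 21 hexamer difluoride; 6 4-hydroxy-2,6-dimethoxybenzaldehyde
Product: 22 heptamer monofluoride (21 with one ring F fluorine replaced by a 4-formyl-3,5-dimethoxyphenoxy group)
Conditions: K2CO3, DMF, 70 °C; 6 (1.05 equiv)
Reagents that add atoms: none
Why: SNAr of one of two equivalent ortho-fluorides by the para-formyl phenoxide, as in step 4; the weak nucleophile is used on the more reactive difluoride so that the temperature can stay moderate.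

Step 15
Reactants: 22 heptamer monofluoride
Product: 23 heptaaryl pentaaldehyde (22 with the remaining fluorine replaced by methoxy)
Conditions: NaOMe (1.1 equiv), THF/MeOH, 0 °C → rt
Reagents that add atoms: sodium methoxide, C[O-].[Na+]
Why: SNAr of the last ortho-fluoride by methoxide, as in step 5, with fluoride leaving far faster than any formyl-activated aryloxide.

Step 16
Reactants: 23 heptaaryl pentaaldehyde
Product: 25 tridecamethyl ether pentaphenol (each formyl group of 23 replaced by OH), via heptamer pentaformate 24 (not isolated)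
Conditions: mCPBA (7.5 equiv), CH2Cl2, 0 °C → rt; Me2S; then K2CO3 (cat.), MeOH, rt, Ar
Reagents that add atoms: mCPBA, OOC(=O)c1cccc(Cl)c1
Why: Peracid adds to each formyl group to give a Criegee adduct, the aryl group migrates to oxygen with loss of 3-chlorobenzoate, and the five aryl formates of 24 are transesterified by methanol once the excess peracid has been reduced by Me2S. The closest known reaction is the Dakin-type Baeyer–Villiger oxidation of 2,4,6-trialkoxybenzaldehydes to phenols, as in steps 1 and 7, here run five times on one substrate. No ring is closed and no stereocentre is formed; five aryl C–C bonds are exchanged for C–O bonds. Aryl must migrate in preference to hydride at all five sites, and every formyl-bearing ring has oxygen on both ortho carbons and on the para carbon, which makes it the better migrating group. The aldehydes should react faster than the peracid hydroxylates the alkoxyarenes, the formates are less electron-rich than free phenols, and the phenols are released only after the oxidant is destroyed.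

Step 17
Reactants: 25 tridecamethyl ether pentaphenol
Product: 26 CNP0137585.0 (octadecahydroxy heptaaryl hexaether)
Conditions: BBr3 (40 equiv), CH2Cl2, −78 °C → rt; MeOH then H2O quench, Ar
Reagents that add atoms: none
Why: Lewis-acid ether cleavage with BBr3, in which bromide attacks the methyl carbon of each O–B adduct; the diaryl ethers offer no sp3 carbon for this attack and should survive.

## Compound list

1 | 2,4,6-trimethoxybenzaldehyde | COc1cc(OC)c(C=O)c(OC)c1 | starting material
2 | 2,4,6-trimethoxyphenyl formate | COc1cc(OC)c(OC=O)c(OC)c1 | intermediate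
3 | 2,4,6-trimethoxyphenol | COc1cc(OC)c(O)c(OC)c1 | intermediate
4 | 2,4,6-trifluorobenzaldehyde | O=Cc1c(F)cc(F)cc1F | starting material
5 | 2,6-difluoro-4-(2,4,6-trimethoxyphenoxy)benzaldehyde | COc1cc(OC)c(Oc2cc(F)c(C=O)c(F)c2)c(OC)c1 | intermediate
6 | 4-hydroxy-2,6-dimethoxybenzaldehyde | COc1cc(O)cc(OC)c1C=O | starting material
7 | 4-hydroxy-3-iodo-2,6-dimethoxybenzaldehyde | COc1cc(O)c(I)c(OC)c1C=O | intermediate
8 | 2-fluoro-6-(4-formyl-2-iodo-3,5-dimethoxyphenoxy)-4-(2,4,6-trimethoxyphenoxy)benzaldehyde | COc1cc(OC)c(Oc2cc(F)c(C=O)c(Oc3cc(OC)c(C=O)c(OC)c3I)c2)c(OC)c1 | intermediate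
9 | 2-(4-formyl-2-iodo-3,5-dimethoxyphenoxy)-6-methoxy-4-(2,4,6-trimethoxyphenoxy)benzaldehyde | COc1cc(OC)c(Oc2cc(OC)c(C=O)c(Oc3cc(OC)c(C=O)c(OC)c3I)c2)c(OC)c1 | intermediate
10 | syringaldehyde | COc1cc(C=O)cc(OC)c1O | starting material
11 | 4-(benzyloxy)-3,5-dimethoxybenzaldehyde | COc1cc(C=O)cc(OC)c1OCc1ccccc1 | intermediate
12 | 4-(benzyloxy)-3,5-dimethoxyphenyl formate | COc1cc(OC=O)cc(OC)c1OCc1ccccc1 | intermediate
13 | 4-(benzyloxy)-3,5-dimethoxyphenol | COc1cc(O)cc(OC)c1OCc1ccccc1 | intermediate
14 | benzyl-protected tetramer A–B–C–D | COc1cc(OC)c(Oc2cc(OC)c(C=O)c(Oc3cc(OC)c(C=O)c(OC)c3Oc3cc(OC)c(OCc4ccccc4)c(OC)c3)c2)c(OC)c1 | intermediate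
15 | tetramer phenol A–B–C–D | COc1cc(OC)c(Oc2cc(OC)c(C=O)c(Oc3cc(OC)c(C=O)c(OC)c3Oc3cc(OC)c(O)c(OC)c3)c2)c(OC)c1 | intermediate
16 | 4-fluoro-2,6-dimethoxybenzaldehyde | COc1cc(F)cc(OC)c1C=O | starting material
17 | 3-bromo-4-fluoro-2,6-dimethoxybenzaldehyde | COc1cc(F)c(Br)c(OC)c1C=O | intermediate
18 | pentamer bromide A–B–C–D–E | COc1cc(OC)c(Oc2cc(OC)c(C=O)c(Oc3cc(OC)c(C=O)c(OC)c3Oc3cc(OC)c(Oc4cc(OC)c(C=O)c(OC)c4Br)c(OC)c3)c2)c(OC)c1 | intermediate
19 | pentamer pinacol boronate A–B–C–D–E | COc1cc(OC)c(Oc2cc(OC)c(C=O)c(Oc3cc(OC)c(C=O)c(OC)c3Oc3cc(OC)c(Oc4cc(OC)c(C=O)c(OC)c4B5OC(C)(C)C(C)(C)O5)c(OC)c3)c2)c(OC)c1 | intermediate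
20 | pentamer phenol A–B–C–D–E | COc1cc(OC)c(Oc2cc(OC)c(C=O)c(Oc3cc(OC)c(C=O)c(OC)c3Oc3cc(OC)c(Oc4cc(OC)c(C=O)c(OC)c4O)c(OC)c3)c2)c(OC)c1 | intermediate
21 | hexamer difluoride A–F | COc1cc(OC)c(Oc2cc(OC)c(C=O)c(Oc3cc(OC)c(C=O)c(OC)c3Oc3cc(OC)c(Oc4cc(OC)c(C=O)c(OC)c4Oc4cc(F)c(C=O)c(F)c4)c(OC)c3)c2)c(OC)c1 | intermediate
22 | heptamer monofluoride A–G | COc1cc(OC)c(Oc2cc(OC)c(C=O)c(Oc3cc(OC)c(C=O)c(OC)c3Oc3cc(OC)c(Oc4cc(OC)c(C=O)c(OC)c4Oc4cc(F)c(C=O)c(Oc5cc(OC)c(C=O)c(OC)c5)c4)c(OC)c3)c2)c(OC)c1 | intermediate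
23 | heptaaryl pentaaldehyde (key-step precursor) | COc1cc(OC)c(Oc2cc(OC)c(C=O)c(Oc3cc(OC)c(C=O)c(OC)c3Oc3cc(OC)c(Oc4cc(OC)c(C=O)c(OC)c4Oc4cc(OC)c(C=O)c(Oc5cc(OC)c(C=O)c(OC)c5)c4)c(OC)c3)c2)c(OC)c1 | intermediate
24 | heptamer pentaformate | COc1cc(OC)c(Oc2cc(OC)c(OC=O)c(Oc3cc(OC)c(OC=O)c(OC)c3Oc3cc(OC)c(Oc4cc(OC)c(OC=O)c(OC)c4Oc4cc(OC)c(OC=O)c(Oc5cc(OC)c(OC=O)c(OC)c5)c4)c(OC)c3)c2)c(OC)c1 | intermediate
25 | tridecamethyl ether pentaphenol (key-step product) | COc1cc(OC)c(Oc2cc(OC)c(O)c(Oc3cc(OC)c(O)c(OC)c3Oc3cc(OC)c(Oc4cc(OC)c(O)c(OC)c4Oc4cc(OC)c(O)c(Oc5cc(OC)c(O)c(OC)c5)c4)c(OC)c3)c2)c(OC)c1 | intermediate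
26 | CNP0137585.0 | Oc1cc(O)c(Oc2cc(O)c(O)c(Oc3cc(O)c(O)c(O)c3Oc3cc(O)c(Oc4cc(O)c(O)c(O)c4Oc4cc(O)c(O)c(Oc5cc(O)c(O)c(O)c5)c4)c(O)c3)c2)c(O)c1 | target

## Step count and risks

Total step count: 17. Longest linear sequence: 13 steps (1, 2, 4, 5, 8, 9, 11, 12, 13, 14, 15, 16, 17).

**Steps most likely to fail**

Step 8 (Ullmann coupling). Copper insertion into the aryl iodide, which sits between a methoxy and a bulky aryloxy group, may be too slow, so that hydrodeiodination or phenoxide-driven ether exchange takes over. Fallback, from 9: Miyaura borylation (B2pin2, XPhos Pd G2, KOAc, dioxane) should give the trimer pinacol boronate F1, and perborate oxidation should give the trimer phenol F2. Separately, purchased 4-bromo-2,6-dimethoxyphenol is benzylated (BnBr, K2CO3) to 2-(benzyloxy)-5-bromo-1,3-dimethoxybenzene F3. The polarity of the copper coupling is then reversed: the hindered phenol F2 is coupled with the unhindered bromide F3 (CuI, picolinic acid, K3PO4, DMSO, 90 °C), the better-precedented pairing, and the route is rejoined at 14.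

Step 12 (borylation and oxidation on the pentamer). Transmetalation at the di-ortho-substituted aryl palladium centre may lag behind protodebromination, and the congested boronate may oxidise slowly. Fallback, from 17: the hydroxyl is installed on the monomer, where the bromide is flanked only by methoxy and fluorine. Borylation should give 4-fluoro-2,6-dimethoxy-3-(4,4,5,5-tetramethyl-1,3,2-dioxaborolan-2-yl)benzaldehyde F4, and perborate oxidation 4-fluoro-3-hydroxy-2,6-dimethoxybenzaldehyde F5. Benzylation gives 3-(benzyloxy)-4-fluoro-2,6-dimethoxybenzaldehyde F6. SNAr with 15 (Cs2CO3, DMSO) gives the benzyl-protected pentamer F7, and hydrogenolysis (H2, Pd/C, EtOAc) rejoins the route at 20.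

Step 16 (fivefold Dakin oxidation). Peracid hydroxylation of the alkoxy-rich rings may compete before all five formyl groups have reacted, or partial formate cleavage may expose phenols to the oxidant. Fallback, from 23: the order of the last two operations is reversed. BBr3 first cleaves the thirteen methyl ethers to give the tridecahydroxy pentaaldehyde F8. Each formyl group then carries free ortho and para hydroxyls, and a classical Dakin oxidation with buffered aqueous H2O2 (boric acid or phosphate, pH 6–7, Ar) should give 26 directly.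

## Further compounds

F1 | step 8 | trimer pinacol boronate (9 with I replaced by pinacolboryl) | COc1cc(OC)c(Oc2cc(OC)c(C=O)c(Oc3cc(OC)c(C=O)c(OC)c3B4OC(C)(C)C(C)(C)O4)c2)c(OC)c1
F2 | step 8 | trimer phenol (9 with I replaced by OH) | COc1cc(OC)c(Oc2cc(OC)c(C=O)c(Oc3cc(OC)c(C=O)c(OC)c3O)c2)c(OC)c1
F3 | step 8 | 2-(benzyloxy)-5-bromo-1,3-dimethoxybenzene | COc1cc(Br)cc(OC)c1OCc1ccccc1
F4 | step 12 | 4-fluoro-2,6-dimethoxy-3-(4,4,5,5-tetramethyl-1,3,2-dioxaborolan-2-yl)benzaldehyde | COc1cc(F)c(B2OC(C)(C)C(C)(C)O2)c(OC)c1C=O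
F5 | step 12 | 4-fluoro-3-hydroxy-2,6-dimethoxybenzaldehyde | COc1cc(F)c(O)c(OC)c1C=O
F6 | step 12 | 3-(benzyloxy)-4-fluoro-2,6-dimethoxybenzaldehyde | COc1cc(F)c(OCc2ccccc2)c(OC)c1C=O
F7 | step 12 | benzyl-protected pentamer (20 as its ring E benzyl ether) | COc1cc(OC)c(Oc2cc(OC)c(C=O)c(Oc3cc(OC)c(C=O)c(OC)c3Oc3cc(OC)c(Oc4cc(OC)c(C=O)c(OC)c4OCc4ccccc4)c(OC)c3)c2)c(OC)c1
F8 | step 16 | tridecahydroxy heptaaryl pentaaldehyde | Oc1cc(O)c(Oc2cc(O)c(C=O)c(Oc3cc(O)c(C=O)c(O)c3Oc3cc(O)c(Oc4cc(O)c(C=O)c(O)c4Oc4cc(O)c(C=O)c(Oc5cc(O)c(C=O)c(O)c5)c4)c(O)c3)c2)c(O)c1
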